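## Retrosynthetic overview

1. 21 ⇐ 19: the trans-fused oxirane (both C–O bonds, C8 and C9) is made last, by photochemical Z→E isomerisation of the ring alkene and oxygen transfer to the E-cycloheptene.
2. 19 ⇐ 14: C4 carbinol by isopropyl addition to the ring ketone; C2 oxygen by hydroxyl-directed epoxidation and reductive opening.
3. 14 ⇐ 13 ⇐ 9 + 11: seven-membered ring by ring-closing metathesis (C8=C9); C5–C6 bond and both centres by an anti aldol.
4. 9 ⇐ 3 ⇐ 1: five-membered ring by aldol condensation; quaternary C1 by two Fráter–Seebach alkylations of (R)-dimethyl malate, whose carbinol carbon becomes C10.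
5. Ring order: cyclopentenone, then cycloheptene, then oxirane.

Assumption: the SMILES is taken literally; it encodes (8R,9R), with C7 and C10 on opposite faces of the oxirane (a trans-fused epoxycycloheptane), so the route delivers that isomer and not the cis-fused one that ordinary epoxidation of the ring alkene would give.

Numbering in names of bicyclic compounds (daucane numbering): C1 = methyl-bearing ring-fusion carbon, C2–C4 = rest of the five-membered ring, C5 = ring-fusion CH, C6–C10 = rest of the seven-membered ring, C14 = methyl on C8, C15 = methyl on C1. β is the face of C15; H-5 is α (trans ring fusion) throughout.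

## Route

Step 1
Reactants: 1 dimethyl (2R)-2-hydroxybutanedioate [dimethyl (R)-malate]
Product: 2 dimethyl (2R,3S)-2-hydroxy-3-(prop-2-en-1-yl)butanedioate
Conditions: LiN(iPr)2 (2.2 equiv), THF, −78 → −20 °C; allyl bromide, −78 °C → rt; H2O
Reagents that add atoms: allyl bromide, C=CCBr
Why: Fráter–Seebach alkylation: the dilithium alkoxide–enolate chelate is allylated on the face anti to the CO2Me group of the carbinol carbon, which sets C3 as S (anti product) from the purchased 2R centre.

Step 2
Reactants: 2 dimethyl (2R,3S)-2-hydroxy-3-(prop-2-en-1-yl)butanedioate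
Product: 3 dimethyl (2R,3R)-2-hydroxy-3-methyl-3-(prop-2-en-1-yl)butanedioate
Conditions: LiN(iPr)2 (2.2 equiv), THF, −78 → −20 °C; MeI, −78 → 0 °C; H2O
Reagents that add atoms: iodomethane, CI
Why: Second Fráter–Seebach alkylation: the chelated enolate of 2 is methylated from the same face as before, so the quaternary carbon (the future C1) is set as 3R under control of the purchased centre.

Step 3
Reactants: 3 dimethyl (2R,3R)-2-hydroxy-3-methyl-3-(prop-2-en-1-yl)butanedioate
Product: 4 dimethyl (2R,3R)-2-[(tert-butyldimethylsilyl)oxy]-3-methyl-3-(prop-2-en-1-yl)butanedioate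
Conditions: tBuMe2SiOTf, 2,6-lutidine, CH2Cl2, 0 °C
Reagents that add atoms: tert-butyldimethylsilyl trifluoromethanesulfonate, CC(C)(C)[Si](C)(C)OS(=O)(=O)C(F)(F)F
Why: Silylation of the hindered secondary hydroxyl protects the future C10 oxygen for the base, hydride and organometallic steps that follow; no stereocentre is touched.

Step 4
Reactants: 4 dimethyl (2R,3R)-2-[(tert-butyldimethylsilyl)oxy]-3-methyl-3-(prop-2-en-1-yl)butanedioate
Product: 6 methyl (2R,3S)-3-[(tert-butyldimethylsilyl)oxy]-2-methyl-2-(prop-2-en-1-yl)pent-4-enoate, via aldehyde 5 (not isolated)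
Conditions: iBu2AlH (1.05 equiv), toluene, −78 °C; then Ph3PCH3Br/KN(SiMe3)2, THF, −78 °C → rt
Reagents that add atoms: methyltriphenylphosphonium bromide (used as its ylide), C[P+](c1ccccc1)(c1ccccc1)c1ccccc1.[Br-]
Why: iBu2AlH half-reduces only the α-silyloxy ester (the other ester sits on the quaternary carbon and is much slower), and the aldehyde is methylenated in the same flask (Wittig reaction) before it can epimerise, giving the vinyl group that becomes C9.

Step 5
Reactants: 6 methyl (2R,3S)-3-[(tert-butyldimethylsilyl)oxy]-2-methyl-2-(prop-2-en-1-yl)pent-4-enoate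
Product: 7 (2R,3S)-3-[(tert-butyldimethylsilyl)oxy]-2-methyl-2-(prop-2-en-1-yl)pent-4-enal
Conditions: iBu2AlH, CH2Cl2, −78 °C
Reagents that add atoms: none
Why: Half-reduction of the remaining neopentyl-type ester stops at the aldehyde because the tetrahedral aluminate is stable at −78 °C; the aldehyde has no α-hydrogen and cannot epimerise.

Step 6
Reactants: 7 (2R,3S)-3-[(tert-butyldimethylsilyl)oxy]-2-methyl-2-(prop-2-en-1-yl)pent-4-enal
Product: 8 (2R,3S)-3-[(tert-butyldimethylsilyl)oxy]-2-methyl-2-(2-oxopropyl)pent-4-enal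
Conditions: PdCl2 (10 mol %), CuCl, O2, DMF/H2O, rt
Reagents that add atoms: water, O
Why: Tsuji–Wacker oxidation converts the unhindered allyl group into the methyl ketone (Markovnikov), while the other vinyl group, flanked by the silyloxy carbinol and the quaternary carbon, is far slower.

Step 7
Reactants: 8 (2R,3S)-3-[(tert-butyldimethylsilyl)oxy]-2-methyl-2-(2-oxopropyl)pent-4-enal
Product: 9 (4S)-4-{(1S)-1-[(tert-butyldimethylsilyl)oxy]prop-2-en-1-yl}-4-methylcyclopent-2-en-1-one
Conditions: KOH, MeOH, rt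
Reagents that add atoms: none
Why: Intramolecular aldol condensation: only the methyl enolate of the ketone can reach the non-enolisable aldehyde, which closes the five-membered ring and dehydrates to the 4,4-disubstituted cyclopentenone without touching either stereocentre.

Step 8
Reactants: 10 3-methylbut-3-en-1-ol
Product: 11 3-methylbut-3-enal
Conditions: Dess–Martin periodinane, NaHCO3, CH2Cl2, 0 °C; used at once as a cold solution
Reagents that add atoms: none
Why: Buffered Dess–Martin oxidation gives the β,γ-unsaturated aldehyde without acid- or base-induced migration of the double bond into conjugation.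

Step 9
Reactants: 9 (4S)-4-{(1S)-1-[(tert-butyldimethylsilyl)oxy]prop-2-en-1-yl}-4-methylcyclopent-2-en-1-one; 11 3-methylbut-3-enal
Product: 13 (1R)-1-[(1R,5R)-5-{(1S)-1-[(tert-butyldimethylsilyl)oxy]prop-2-en-1-yl}-5-methyl-2-oxocyclopent-3-en-1-yl]-3-methylbut-3-en-1-yl 3,4-dimethoxybenzoate, via lithium aldolate 12 (not isolated)
Conditions: LiN(iPr)2, THF, −78 °C; 11; then 3,4-(MeO)2C6H3COCl, −78 → −30 °C
Reagents that add atoms: 3,4-dimethoxybenzoyl chloride, COc1ccc(C(Cl)=O)cc1OC
Why: Aldol addition of the kinetic lithium enolate (C5 is the only enolisable position of 9): the aldehyde adds anti to the bulky silyloxyallyl group on the neighbouring quaternary carbon (sets C5), the cyclic E-enolate reacts through a Zimmerman–Traxler chair to give the anti aldol (sets C6 as R), and the aldolate is acylated in the flask.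

Step 10
Reactants: 13 (1R)-1-[(1R,5R)-5-{(1S)-1-[(tert-butyldimethylsilyl)oxy]prop-2-en-1-yl}-5-methyl-2-oxocyclopent-3-en-1-yl]-3-methylbut-3-en-1-yl 3,4-dimethoxybenzoate
Product: 14 trans-fused dienone 6α-(3,4-dimethoxybenzoyloxy)-10α-(tert-butyldimethylsilyloxy)-1β,8-dimethylbicyclo[5.3.0]deca-2,8-dien-4-one (daucane numbering)
Conditions: second-generation Grubbs catalyst RuCl2(H2IMes)(PCy3)(=CHPh) (5 mol %), toluene, 80 °C
Reagents that add atoms: none
Why: Ring-closing metathesis of the vinyl group and the 1,1-disubstituted alkene closes the seven-membered ring as the Z-trisubstituted C8=C9 alkene; the trans ring fusion follows from the trans arrangement of the two chains set in step 9.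

Step 11
Reactants: 14 trans-fused dienone (daucane numbering: 4-oxo, 2,8-diene, 6α-aroyloxy, 10α-silyloxy)
Product: 15 6α-(3,4-dimethoxybenzoyloxy)-10α-(tert-butyldimethylsilyloxy)dauca-2,8-dien-4β-ol (isopropyl 4α)
Conditions: iPrMgCl, CeCl3, THF, −78 °C
Reagents that add atoms: isopropylmagnesium chloride, CC(C)[Mg]Cl
Why: 1,2-Addition of the weakly basic organocerium reagent to the enone carbonyl occurs from the α face, anti to the C5–C6 bond and the angular methyl, giving the 4β-hydroxy-4α-isopropyl centre without β-elimination of the acyloxy group.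

Step 12
Reactants: 15 6α-(3,4-dimethoxybenzoyloxy)-10α-(tert-butyldimethylsilyloxy)dauca-2,8-dien-4β-ol
Product: 16 2β,3β-epoxy-6α-(3,4-dimethoxybenzoyloxy)-10α-(tert-butyldimethylsilyloxy)dauc-8-en-4β-ol
Conditions: VO(acac)2 (5 mol %), tBuOOH, CH2Cl2, 0 °C → rt
Reagents that add atoms: tert-butyl hydroperoxide, CC(C)(C)OO
Why: Hydroxyl-directed epoxidation of the tertiary allylic alcohol delivers oxygen to C2=C3 syn to the 4β-hydroxyl, giving the 2β,3β-epoxide and leaving the remote C8=C9 alkene untouched.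

Step 13
Reactants: 16 2β,3β-epoxy-6α-(3,4-dimethoxybenzoyloxy)-10α-(tert-butyldimethylsilyloxy)dauc-8-en-4β-ol
Product: 17 6α-(3,4-dimethoxybenzoyloxy)-10α-(tert-butyldimethylsilyloxy)dauc-8-ene-2β,4β-diol
Conditions: Cp2TiCl2 (10 mol %), Zn, 2,4,6-collidine·HCl, 1,4-cyclohexadiene, THF, rt
Reagents that add atoms: none
Why: Titanocene-catalysed reductive epoxide opening: trivalent titanium, held by the neighbouring 4-hydroxyl, cleaves the C3–O bond, the C3 radical takes a hydrogen atom from 1,4-cyclohexadiene, and the 2β C–O bond is kept, giving the cis-1,3-diol under conditions that spare the esters.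

Step 14
Reactants: 17 6α-(3,4-dimethoxybenzoyloxy)-10α-(tert-butyldimethylsilyloxy)dauc-8-ene-2β,4β-diol
Product: 18 2β-acetoxy-6α-(3,4-dimethoxybenzoyloxy)-10α-(tert-butyldimethylsilyloxy)dauc-8-en-4β-ol
Conditions: Ac2O, DMAP, Et3N, CH2Cl2, 0 °C
Reagents that add atoms: acetic anhydride, CC(=O)OC(C)=O
Why: Acetylation takes place only at the secondary 2β-hydroxyl, the tertiary 4-hydroxyl being unreactive.

Step 15
Reactants: 18 2β-acetoxy-6α-(3,4-dimethoxybenzoyloxy)-10α-(tert-butyldimethylsilyloxy)dauc-8-en-4β-ol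
Product: 19 (1R,2S,4S,5R,6R,10S)-2β-acetoxy-6α-(3,4-dimethoxybenzoyloxy)dauc-8-ene-4β,10α-diol
Conditions: HF·pyridine, THF, 0 °C → rt
Reagents that add atoms: none
Why: Fluoride-mediated desilylation under weakly acidic conditions frees the 10α-hydroxyl without acyl migration or ester cleavage.

Step 16
Reactants: 19 (1R,2S,4S,5R,6R,10S)-2β-acetoxy-6α-(3,4-dimethoxybenzoyloxy)dauc-8-ene-4β,10α-diol
Product: 21 (1R,2S,4S,5R,6R,8R,9R,10R)-2-acetoxy-8,9-epoxy-4,10-dihydroxydaucan-6-yl 3,4-dimethoxybenzoate (trans-fused 8,9-oxirane), via E-cycloheptene 20 (not isolated)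
Conditions: hν 300 nm, Et2O, −90 °C (cooled flow loop); stream met in the dark by dimethyldioxirane, acetone, −90 °C; recycle
Reagents that add atoms: dimethyldioxirane, CC1(C)OO1
Why: Proposed new method: excitation of the built-in 3,4-dimethoxybenzoate at 300 nm is expected to sensitise Z→E isomerisation of the neighbouring C8=C9 bond through an intramolecular exciplex; of the two planar-chiral E-cycloheptenes only the one whose twist continues the helical twist imposed by the trans ring fusion (C7 above, C10 below the alkene plane) should be accessible, it persists at −90 °C, and its single exposed face, which lies syn to the 10α-hydroxyl at C9, takes an oxygen atom suprafacially from the dioxirane (hydrogen-bond assisted) to give the trans-fused (8R,9R)-oxirane while unreacted Z-alkene is recycled; the closest known chemistry is the arene-carboxylate-sensitised photoisomerisation of cycloheptene to the trappable E-isomer at low temperature and the stereospecific dioxirane epoxidation of trans-cyclooctenes to trans-fused epoxides.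

## Compound list

1 | dimethyl (2R)-2-hydroxybutanedioate [dimethyl (R)-malate] | COC(=O)[C@H](O)CC(=O)OC | starting material
2 | dimethyl (2R,3S)-2-hydroxy-3-(prop-2-en-1-yl)butanedioate | COC(=O)[C@@H](CC=C)[C@@H](O)C(=O)OC | intermediate
3 | dimethyl (2R,3R)-2-hydroxy-3-methyl-3-(prop-2-en-1-yl)butanedioate | COC(=O)[C@](C)(CC=C)[C@@H](O)C(=O)OC | intermediate
4 | dimethyl (2R,3R)-2-[(tert-butyldimethylsilyl)oxy]-3-methyl-3-(prop-2-en-1-yl)butanedioate | COC(=O)[C@](C)(CC=C)[C@@H](O[Si](C)(C)C(C)(C)C)C(=O)OC | intermediate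
5 | methyl (2R,3R)-3-[(tert-butyldimethylsilyl)oxy]-2-methyl-4-oxo-2-(prop-2-en-1-yl)butanoate | COC(=O)[C@](C)(CC=C)[C@@H](O[Si](C)(C)C(C)(C)C)C=O | intermediate
6 | methyl (2R,3S)-3-[(tert-butyldimethylsilyl)oxy]-2-methyl-2-(prop-2-en-1-yl)pent-4-enoate | COC(=O)[C@](C)(CC=C)[C@@H](O[Si](C)(C)C(C)(C)C)C=C | intermediate
7 | (2R,3S)-3-[(tert-butyldimethylsilyl)oxy]-2-methyl-2-(prop-2-en-1-yl)pent-4-enal | O=C[C@](C)(CC=C)[C@@H](O[Si](C)(C)C(C)(C)C)C=C | intermediate
8 | (2R,3S)-3-[(tert-butyldimethylsilyl)oxy]-2-methyl-2-(2-oxopropyl)pent-4-enal | O=C[C@](C)(CC(C)=O)[C@@H](O[Si](C)(C)C(C)(C)C)C=C | intermediate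
9 | (4S)-4-{(1S)-1-[(tert-butyldimethylsilyl)oxy]prop-2-en-1-yl}-4-methylcyclopent-2-en-1-one | O=C1C=C[C@@](C)([C@@H](O[Si](C)(C)C(C)(C)C)C=C)C1 | intermediate
10 | 3-methylbut-3-en-1-ol | CC(=C)CCO | starting material
11 | 3-methylbut-3-enal | CC(=C)CC=O | intermediate
12 | lithium (1R)-1-[(1R,5R)-5-{(1S)-1-[(tert-butyldimethylsilyl)oxy]prop-2-en-1-yl}-5-methyl-2-oxocyclopent-3-en-1-yl]-3-methylbut-3-en-1-olate | [Li+].[O-][C@H](CC(C)=C)[C@@H]1C(=O)C=C[C@@]1(C)[C@@H](O[Si](C)(C)C(C)(C)C)C=C | intermediate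
13 | (1R)-1-[(1R,5R)-5-{(1S)-1-[(tert-butyldimethylsilyl)oxy]prop-2-en-1-yl}-5-methyl-2-oxocyclopent-3-en-1-yl]-3-methylbut-3-en-1-yl 3,4-dimethoxybenzoate | COc1ccc(C(=O)O[C@H](CC(C)=C)[C@@H]2C(=O)C=C[C@@]2(C)[C@@H](O[Si](C)(C)C(C)(C)C)C=C)cc1OC | intermediate
14 | trans-fused dienone: 6α-(3,4-dimethoxybenzoyloxy)-10α-(tert-butyldimethylsilyloxy)-1β,8-dimethylbicyclo[5.3.0]deca-2,8-dien-4-one (daucane numbering, 5α-H) | COc1ccc(C(=O)O[C@@H]2CC(C)=C[C@H](O[Si](C)(C)C(C)(C)C)[C@]3(C)C=CC(=O)[C@@H]23)cc1OC | intermediate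
15 | 6α-(3,4-dimethoxybenzoyloxy)-10α-(tert-butyldimethylsilyloxy)dauca-2,8-dien-4β-ol (isopropyl 4α, 5α-H) | COc1ccc(C(=O)O[C@@H]2CC(C)=C[C@H](O[Si](C)(C)C(C)(C)C)[C@]3(C)C=C[C@](O)(C(C)C)[C@@H]23)cc1OC | intermediate
16 | 2β,3β-epoxy-6α-(3,4-dimethoxybenzoyloxy)-10α-(tert-butyldimethylsilyloxy)dauc-8-en-4β-ol | COc1ccc(C(=O)O[C@@H]2CC(C)=C[C@H](O[Si](C)(C)C(C)(C)C)[C@]3(C)[C@H]4O[C@H]4[C@](O)(C(C)C)[C@@H]23)cc1OC | intermediate
17 | 6α-(3,4-dimethoxybenzoyloxy)-10α-(tert-butyldimethylsilyloxy)dauc-8-ene-2β,4β-diol | COc1ccc(C(=O)O[C@@H]2CC(C)=C[C@H](O[Si](C)(C)C(C)(C)C)[C@]3(C)[C@@H](O)C[C@](O)(C(C)C)[C@@H]23)cc1OC | intermediate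
18 | 2β-acetoxy-6α-(3,4-dimethoxybenzoyloxy)-10α-(tert-butyldimethylsilyloxy)dauc-8-en-4β-ol | COc1ccc(C(=O)O[C@@H]2CC(C)=C[C@H](O[Si](C)(C)C(C)(C)C)[C@]3(C)[C@@H](OC(C)=O)C[C@](O)(C(C)C)[C@@H]23)cc1OC | intermediate
19 | (1R,2S,4S,5R,6R,10S)-2β-acetoxy-6α-(3,4-dimethoxybenzoyloxy)dauc-8-ene-4β,10α-diol (Z ring alkene) | COc1ccc(C(=O)O[C@@H]2CC(C)=C[C@H](O)[C@]3(C)[C@@H](OC(C)=O)C[C@](O)(C(C)C)[C@@H]23)cc1OC | intermediate
20 | (8E)-isomer of 19 (trans-cycloheptene; C7 above and C10 below the alkene plane) | COc1ccc(C(=O)O[C@@H]2C/C(C)=C/[C@H](O)[C@]3(C)[C@@H](OC(C)=O)C[C@](O)(C(C)C)[C@@H]23)cc1OC | intermediate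
21 | (1R,2S,4S,5R,6R,8R,9R,10R)-2-acetoxy-8,9-epoxy-4,10-dihydroxydaucan-6-yl 3,4-dimethoxybenzoate (CNP0197096.4) | COc1ccc(C(=O)O[C@@H]2C[C@@]3(C)O[C@@H]3[C@H](O)[C@]3(C)[C@@H](OC(C)=O)C[C@](O)(C(C)C)[C@@H]23)cc1OC | target

## Step count and risks

Total steps: 16. Longest linear sequence: 15 (steps 1–7 and 9–16; step 8 makes the aldehyde partner).

The three steps most likely to fail:

**Step 9 (aldol with a β,γ-unsaturated aldehyde, two new centres).** Proton transfer to the acidic aldehyde 11, erosion of the anti selectivity, or elimination of the new aroyloxy group could spoil it. The fallback sets out from 9 and comes back at 13. The α′ position of 9 is brominated (LiN(SiMe3)2, then N-bromosuccinimide, THF, −78 °C) to the 5-bromo derivative of 9 F1. Its samarium enolate is generated reductively and without base (SmI2, divalent samarium, THF, −78 °C, Reformatsky-type) in the presence of 11, which gives the free anti aldol F2. Separate acylation with 3,4-dimethoxybenzoyl chloride (pyridine, DMAP, CH2Cl2, 0 °C) gives 13.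

**Step 13 (regiochemistry of the radical epoxide opening).** Both epoxide carbons are secondary, and cleavage of the C2–O bond or deoxygenation to the alkene would compete. The fallback sets out from 15 (bypassing 16) and comes back at 17. The tertiary hydroxyl is silylated with chlorodimethylsilane (Et3N, CH2Cl2) to the 4-O-dimethylsilyl ether of 15 F3. Intramolecular hydrosilylation (Pt2[(CH2=CHSiMe2)2O]3, toluene, 60 °C) delivers silicon to C2 from the β face and gives the bridged oxasilolane F4. Tamao oxidation (H2O2, KF, KHCO3, THF/MeOH) replaces silicon by hydroxyl with retention and gives 17.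

**Step 16 (the proposed new step).** The E-cycloheptene may form inefficiently by self-sensitisation, or revert before it is trapped. The fallback uses known operations; it sets out from 19 and comes back at 21. Compound 19 is photoisomerised in a closed flow loop (254 nm, methyl benzoate as sensitiser, Et2O/hexane, cooled) through a cold column of AgNO3 on silica. This is the established silver-capture method for making and storing trans-cycloheptenes, and the column retains the E-alkene as the silver nitrate complex of the (8E)-isomer of 19 F5. The complex is eluted cold and decomplexed with aqueous NaCl/NH3 at −78 °C directly into dimethyldioxirane in acetone/CH2Cl2, whose stereospecific oxygen transfer gives 21.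

Further compounds

F1 | step 9 | 5-bromo derivative of 9 (both C5 epimers): (4S)-5-bromo-4-{(1S)-1-[(tert-butyldimethylsilyl)oxy]prop-2-en-1-yl}-4-methylcyclopent-2-en-1-one | O=C1C=C[C@@](C)([C@@H](O[Si](C)(C)C(C)(C)C)C=C)C1Br
F2 | step 9 | free anti aldol: (4R,5R)-4-{(1S)-1-[(tert-butyldimethylsilyl)oxy]prop-2-en-1-yl}-5-[(1R)-1-hydroxy-3-methylbut-3-en-1-yl]-4-methylcyclopent-2-en-1-one | O[C@H](CC(C)=C)[C@@H]1C(=O)C=C[C@@]1(C)[C@@H](O[Si](C)(C)C(C)(C)C)C=C
F3 | step 13 | 4-O-dimethylsilyl ether of 15 | COc1ccc(C(=O)O[C@@H]2CC(C)=C[C@H](O[Si](C)(C)C(C)(C)C)[C@]3(C)C=C[C@](O[SiH](C)C)(C(C)C)[C@@H]23)cc1OC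
F4 | step 13 | bridged oxasilolane (C2β–SiMe2–O–C4β) of the 6α-aroyloxy-10α-silyloxy-dauc-8-ene | COc1ccc(C(=O)O[C@@H]2CC(C)=C[C@H](O[Si](C)(C)C(C)(C)C)[C@]3(C)[C@@H]4C[C@](O[Si]4(C)C)(C(C)C)[C@@H]23)cc1OC
F5 | step 16 | silver nitrate complex of the (8E)-isomer of 19 | COc1ccc(C(=O)O[C@@H]2C/C(C)=C/[C@H](O)[C@]3(C)[C@@H](OC(C)=O)C[C@](O)(C(C)C)[C@@H]23)cc1OC.[Ag+].[O-][N+](=O)[O-]
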